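C7–CH2–C3' bridge (last bond): dihydrobenzofuran diol 19 + pyranone 24 + one CH2 unit by Mannich/Michael union; the pyranone ring is made separately from ethyl 3-oxopentanoate.
Side chain on C2: C1''=CH2 by titanium methylenation of a ketone; C1''–C2'' by Fukuyama coupling of thioester 14 with homoprenylzinc reagent 16.
Feature the strategy rests on: ring atoms O1–C2–C3–C3a–C7a of the dihydrofuran ring, whose only stereocentre C2 carries O1 and C1''. With C1'' as a carbonyl, O1–C2–C1'' is an aryloxyacetyl unit on the C7a oxygen and C3 is a benzylic chloride on C3a, so one auxiliary-controlled intramolecular enolate alkylation (11 to 13) forms C2–C3, the ring and the C2 configuration.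
Precursor 11 from 2,4,6-trihydroxyacetophenone: para oxygen set apart as benzyl ether, ortho oxygens as MOM ethers, C3 by phenol Mannich reaction, O1–C2 by O-alkylation with bromoacetyl oxazolidinone 9, NMe2 exchanged for Cl with ethyl chloroformate.
Ring order: benzene ring present from the start, dihydrofuran ring in step 8, pyranone ring in step 15, union in step 16.

Key step: step 8

Assumption: atoms are numbered as in 2,3-dihydro-1-benzofuran (O1, C2, C3, C3a, C4 to C7, C7a); the side-chain carbon on C2 is C1'' and the pyranone carbon at the bridge is C3'. The target stereocentre C2 is (R), and anhydrous 2,4,6-trihydroxyacetophenone is used.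

Step 1
Reactants: 1 2,4,6-trihydroxyacetophenone
Product: 2 1-[4-(benzyloxy)-2,6-dihydroxyphenyl]ethanone
Conditions: BnBr (1.0 equiv), K2CO3 (1.05 equiv), DMF, 0 °C → rt
Reagents that add atoms: benzyl bromide BrCc1ccccc1
Why: Williamson etherification with one equivalent of base should occur at the 4-hydroxyl, which is the most acidic phenol and the only one not hydrogen-bonded to or flanked by the acetyl group.

Step 2
Reactants: 2 1-[4-(benzyloxy)-2,6-dihydroxyphenyl]ethanone
Product: 3 1-[4-(benzyloxy)-2,6-bis(methoxymethoxy)phenyl]ethanone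
Conditions: NaH (2.2 equiv), MOMCl (2.2 equiv), DMF, 0 °C → rt
Reagents that add atoms: chloromethyl methyl ether COCCl
Why: O-alkylation of both sodium phenoxides (Williamson-type acetal ether formation) should protect the two ortho hydroxyls, NaH being strong enough to break the hydrogen bond to the carbonyl.

Step 3
Reactants: 3 1-[4-(benzyloxy)-2,6-bis(methoxymethoxy)phenyl]ethanone
Product: 4 1-[4-hydroxy-2,6-bis(methoxymethoxy)phenyl]ethanone
Conditions: H2 (1 atm), 10% Pd/C, EtOAc, rt
Reagents that add atoms: none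
Why: Catalytic hydrogenolysis of the aryl benzyl ether should free the para phenol while the acetal ethers and the twisted aryl ketone remain untouched.

Step 4
Reactants: 4 1-[4-hydroxy-2,6-bis(methoxymethoxy)phenyl]ethanone
Product: 5 1-{3-[(dimethylamino)methyl]-4-hydroxy-2,6-bis(methoxymethoxy)phenyl}ethanone
Conditions: CH2=NMe2+ I− (1.05 equiv), K2CO3, CH2Cl2, rt
Reagents that add atoms: dimethylmethylideneammonium iodide C=[N+](C)C.[I-]
Why: Phenol Mannich reaction (electrophilic substitution by the preformed iminium ion) should take place at one of the two equivalent carbons ortho to the free hydroxyl, and the single equivalent of iminium salt limits double aminomethylation.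

Step 5
Reactants: 6 (S)-4-benzyloxazolidin-2-one; 7 bromoacetyl bromide
Product: 9 (4S)-4-benzyl-3-(bromoacetyl)-1,3-oxazolidin-2-one, via lithium oxazolidinide 8 (not isolated)
Conditions: n-BuLi (1.0 equiv), THF, −78 °C; then BrCH2COBr, −78 → 0 °C
Reagents that add atoms: none
Why: N-acylation of the lithiated oxazolidinone is the standard route to such imides, and the acyl bromide reacts far faster than the alkyl bromide.

Step 6
Reactants: 5 1-{3-[(dimethylamino)methyl]-4-hydroxy-2,6-bis(methoxymethoxy)phenyl}ethanone; 9 (4S)-4-benzyl-3-(bromoacetyl)-1,3-oxazolidin-2-one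
Product: 10 (4S)-3-{2-[4-acetyl-2-[(dimethylamino)methyl]-3,5-bis(methoxymethoxy)phenoxy]acetyl}-4-benzyl-1,3-oxazolidin-2-one
Conditions: Cs2CO3 (1.2 equiv), MeCN, 0 °C → rt
Reagents that add atoms: none
Why: Williamson etherification of the caesium phenoxide with the very reactive alpha-bromo imide should outrun quaternisation of the hindered benzylic amine and installs O1–C2 together with the auxiliary.

Step 7
Reactants: 10 (4S)-3-{2-[4-acetyl-2-[(dimethylamino)methyl]-3,5-bis(methoxymethoxy)phenoxy]acetyl}-4-benzyl-1,3-oxazolidin-2-one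
Product: 11 (4S)-3-{2-[4-acetyl-2-(chloromethyl)-3,5-bis(methoxymethoxy)phenoxy]acetyl}-4-benzyl-1,3-oxazolidin-2-one
Conditions: ClCO2Et (1.5 equiv), CH2Cl2, 0 °C → rt; volatiles removed under high vacuum, crude chloride used at once
Reagents that add atoms: ethyl chloroformate CCOC(=O)Cl
Why: Chloroformate dealkylation of a benzylic tertiary amine (von Braun-type): chloride opens the acylammonium ion at the electron-rich benzylic carbon, giving the benzylic chloride and a neutral carbamate under non-acidic conditions that spare imide, ketone and acetals.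

Step 8
Reactants: 11 (4S)-3-{2-[4-acetyl-2-(chloromethyl)-3,5-bis(methoxymethoxy)phenoxy]acetyl}-4-benzyl-1,3-oxazolidin-2-one
Product: 13 (4S)-3-{[(2R)-5-acetyl-4,6-bis(methoxymethoxy)-2,3-dihydro-1-benzofuran-2-yl]carbonyl}-4-benzyl-1,3-oxazolidin-2-one, via sodium Z-enolate 12 (not isolated)
Conditions: NaN(SiMe3)2 (1.05 equiv), THF (0.02 M), −78 → −40 °C; AcOH quench
Reagents that add atoms: none
Why: Proposed new method: NaN(SiMe3)2 deprotonates the imide CH2 to give the sodium-chelated Z-enolate 12, whose carbon C2 displaces chloride from the benzylic carbon C3 on the ortho position of the same aryl ether, forming C2–C3. The closest known reaction type is the oxazolidinone-controlled alkylation of glycolate imide enolates with benzylic and allylic halides, which has not been used as a ring closure of an aryloxyacetyl imide onto an ortho halomethyl group. The dihydrofuran ring closes in a 5-exo-tet mode with the enolate double bond outside the new ring, which is stereoelectronically allowed, whereas O-alkylation would require a seven-membered ring. The C2 stereocentre is controlled by the 4-benzyl group of the auxiliary, which shields one face of the chelated enolate so that C3 bonds to the open face; by analogy with intermolecular alkylations of the (S)-auxiliary this should give (2R), and because the aryl ring can turn about the O1–C2 bond to reach either face the tether should not override the auxiliary. The step needs facial selectivity (auxiliary), deprotonation at the imide and not at the acetyl methyl (the imide is the more acidic site, one equivalent of base at −78 °C, and any ketone enolate cannot cyclise and should hand its charge on to the imide), and ring closure ahead of intermolecular alkylation (proximity and high dilution).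

Step 9
Reactants: 13 (4S)-3-{[(2R)-5-acetyl-4,6-bis(methoxymethoxy)-2,3-dihydro-1-benzofuran-2-yl]carbonyl}-4-benzyl-1,3-oxazolidin-2-one
Product: 14 S-ethyl (2R)-5-acetyl-4,6-bis(methoxymethoxy)-2,3-dihydro-1-benzofuran-2-carbothioate
Conditions: EtSH (3 equiv), n-BuLi (2 equiv), THF, 0 °C; NH4Cl quench
Reagents that add atoms: ethanethiol CCS
Why: Thiolate transacylation at the exocyclic imide carbonyl is a standard auxiliary cleavage under weakly basic conditions, so C2 should not epimerise and the hindered acetyl group is left alone.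

Step 10
Reactants: 15 5-bromo-2-methylpent-2-ene
Product: 16 (4-methylpent-3-en-1-yl)zinc bromide (titrated THF solution)
Conditions: Zn dust (activated with BrCH2CH2Br and Me3SiCl), LiCl, THF, 50 °C
Reagents that add atoms: zinc [Zn]
Why: Oxidative insertion of LiCl-activated zinc into a primary alkyl bromide is an established route to alkylzinc halides, and the trisubstituted alkene is inert.

Step 11
Reactants: 14 S-ethyl (2R)-5-acetyl-4,6-bis(methoxymethoxy)-2,3-dihydro-1-benzofuran-2-carbothioate; 16 (4-methylpent-3-en-1-yl)zinc bromide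
Product: 17 1-[(2R)-5-acetyl-4,6-bis(methoxymethoxy)-2,3-dihydro-1-benzofuran-2-yl]-5-methylhex-4-en-1-one
Conditions: PdCl2(PPh3)2 (5 mol %), THF/toluene, rt; NH4Cl quench
Reagents that add atoms: none
Why: Fukuyama coupling: the acylpalladium species from insertion into the C–S bond transmetallates with the alkylzinc and gives the ketone without over-addition, under neutral conditions that tolerate the aryl ketone, the acetals and the alpha stereocentre.

Step 12
Reactants: 17 1-[(2R)-5-acetyl-4,6-bis(methoxymethoxy)-2,3-dihydro-1-benzofuran-2-yl]-5-methylhex-4-en-1-one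
Product: 18 1-[(2R)-4,6-bis(methoxymethoxy)-2-(6-methylhepta-1,5-dien-2-yl)-2,3-dihydro-1-benzofuran-5-yl]ethanone
Conditions: Zn, CH2Br2, TiCl4, THF, −40 → 5 °C (reagent pre-formed and aged); then 17, CH2Cl2, 0 °C → rt
Reagents that add atoms: dibromomethane BrCBr
Why: Takai–Lombardo methylenation with a non-basic titanium methylidene species should convert the unhindered, alpha-oxygen-activated dialkyl ketone without epimerising C2, while the acetyl group between two ortho substituents is too shielded to react at a comparable rate.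

Step 13
Reactants: 18 1-[(2R)-4,6-bis(methoxymethoxy)-2-(6-methylhepta-1,5-dien-2-yl)-2,3-dihydro-1-benzofuran-5-yl]ethanone
Product: 19 1-[(2R)-4,6-dihydroxy-2-(6-methylhepta-1,5-dien-2-yl)-2,3-dihydro-1-benzofuran-5-yl]ethanone
Conditions: HCl (0.5 M), MeOH, 0 °C → rt
Reagents that add atoms: none
Why: Acid-catalysed acetal exchange with methanol removes the methoxymethyl ethers, which are especially labile ortho to the acetyl group, under conditions mild enough that the two alkenes and the allylic C2–O1 bond should survive.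

Step 14
Reactants: 20 ethyl 3-oxopentanoate; 21 N-methoxy-N-methylpropanamide
Product: 23 ethyl 4-methyl-3,5-dioxoheptanoate, via dilithium dienolate 22 (not isolated)
Conditions: LiN(i-Pr)2 (2.1 equiv), THF, −78 → 0 °C; then 21, −78 °C → rt; aqueous HCl quench
Reagents that add atoms: none
Why: Claisen-type gamma-acylation of the beta-keto ester dianion at its more nucleophilic terminal carbon gives the 3,5-dioxo ester, whose new C4 centre is enolisable and of no consequence.

Step 15
Reactants: 23 ethyl 4-methyl-3,5-dioxoheptanoate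
Product: 24 6-ethyl-4-hydroxy-5-methyl-2H-pyran-2-one
Conditions: DBU, toluene, reflux; then aqueous HCl
Reagents that add atoms: none
Why: Base-mediated lactonisation of the enolised 3,5-dioxo ester (intramolecular transesterification) is the standard route to 4-hydroxy-2-pyranones.

Step 16
Reactants: 19 1-[(2R)-4,6-dihydroxy-2-(6-methylhepta-1,5-dien-2-yl)-2,3-dihydro-1-benzofuran-5-yl]ethanone; 24 6-ethyl-4-hydroxy-5-methyl-2H-pyran-2-one
Product: 27 3-{[(2R)-5-acetyl-4,6-dihydroxy-2-(6-methylhepta-1,5-dien-2-yl)-2,3-dihydro-1-benzofuran-7-yl]methyl}-6-ethyl-4-hydroxy-5-methyl-2H-pyran-2-one (the target), via pyranone Mannich base 25 (not isolated), via methylidenepyrandione 26 (not isolated)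
Conditions: 24 (1.2 equiv), CH2=NMe2+ I− (1.2 equiv), CH2Cl2, rt; then 19, 40 °C
Reagents that add atoms: dimethylmethylideneammonium iodide C=[N+](C)C.[I-]
Why: Mannich reaction of the pyranone at C3, loss of dimethylamine to the 3-methylidenepyran-2,4-dione and Michael-type addition of the acylphloroglucinol ring through C7, its only free ring carbon, is the established way to methylene-bridged pyranone–acylphloroglucinols.

Compound list
1 | 2,4,6-trihydroxyacetophenone | CC(=O)c1c(O)cc(O)cc1O | starting material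
2 | 1-[4-(benzyloxy)-2,6-dihydroxyphenyl]ethanone | CC(=O)c1c(O)cc(OCc2ccccc2)cc1O | intermediate
3 | 1-[4-(benzyloxy)-2,6-bis(methoxymethoxy)phenyl]ethanone | CC(=O)c1c(OCOC)cc(OCc2ccccc2)cc1OCOC | intermediate
4 | 1-[4-hydroxy-2,6-bis(methoxymethoxy)phenyl]ethanone | CC(=O)c1c(OCOC)cc(O)cc1OCOC | intermediate
5 | 1-{3-[(dimethylamino)methyl]-4-hydroxy-2,6-bis(methoxymethoxy)phenyl}ethanone | CC(=O)c1c(OCOC)cc(O)c(CN(C)C)c1OCOC | intermediate
6 | (S)-4-benzyloxazolidin-2-one | O=C1N[C@@H](Cc2ccccc2)CO1 | starting material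
7 | bromoacetyl bromide | O=C(Br)CBr | starting material
8 | lithium (4S)-4-benzyl-2-oxo-1,3-oxazolidin-3-ide | [Li]N1[C@@H](Cc2ccccc2)COC1=O | intermediate
9 | (4S)-4-benzyl-3-(bromoacetyl)-1,3-oxazolidin-2-one | O=C(CBr)N1[C@@H](Cc2ccccc2)COC1=O | intermediate
10 | (4S)-3-{2-[4-acetyl-2-[(dimethylamino)methyl]-3,5-bis(methoxymethoxy)phenoxy]acetyl}-4-benzyl-1,3-oxazolidin-2-one | O=C(COc1cc(OCOC)c(C(C)=O)c(OCOC)c1CN(C)C)N1[C@@H](Cc2ccccc2)COC1=O | intermediate
11 | (4S)-3-{2-[4-acetyl-2-(chloromethyl)-3,5-bis(methoxymethoxy)phenoxy]acetyl}-4-benzyl-1,3-oxazolidin-2-one | O=C(COc1cc(OCOC)c(C(C)=O)c(OCOC)c1CCl)N1[C@@H](Cc2ccccc2)COC1=O | intermediate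
12 | sodium Z-enolate of 11 | [Na+].[O-]/C(=C\Oc1cc(OCOC)c(C(C)=O)c(OCOC)c1CCl)N1[C@@H](Cc2ccccc2)COC1=O | intermediate
13 | (4S)-3-{[(2R)-5-acetyl-4,6-bis(methoxymethoxy)-2,3-dihydro-1-benzofuran-2-yl]carbonyl}-4-benzyl-1,3-oxazolidin-2-one | O=C([C@H]1Cc2c(OCOC)c(C(C)=O)c(OCOC)cc2O1)N1[C@@H](Cc2ccccc2)COC1=O | intermediate
14 | S-ethyl (2R)-5-acetyl-4,6-bis(methoxymethoxy)-2,3-dihydro-1-benzofuran-2-carbothioate | CCSC(=O)[C@H]1Cc2c(OCOC)c(C(C)=O)c(OCOC)cc2O1 | intermediate
15 | 5-bromo-2-methylpent-2-ene | CC(C)=CCCBr | starting material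
16 | (4-methylpent-3-en-1-yl)zinc bromide | CC(C)=CCC[Zn]Br | intermediate
17 | 1-[(2R)-5-acetyl-4,6-bis(methoxymethoxy)-2,3-dihydro-1-benzofuran-2-yl]-5-methylhex-4-en-1-one | CC(C)=CCCC(=O)[C@H]1Cc2c(OCOC)c(C(C)=O)c(OCOC)cc2O1 | intermediate
18 | 1-[(2R)-4,6-bis(methoxymethoxy)-2-(6-methylhepta-1,5-dien-2-yl)-2,3-dihydro-1-benzofuran-5-yl]ethanone | C=C(CCC=C(C)C)[C@H]1Cc2c(OCOC)c(C(C)=O)c(OCOC)cc2O1 | intermediate
19 | 1-[(2R)-4,6-dihydroxy-2-(6-methylhepta-1,5-dien-2-yl)-2,3-dihydro-1-benzofuran-5-yl]ethanone | C=C(CCC=C(C)C)[C@H]1Cc2c(O)c(C(C)=O)c(O)cc2O1 | intermediate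
20 | ethyl 3-oxopentanoate | CCC(=O)CC(=O)OCC | starting material
21 | N-methoxy-N-methylpropanamide | CCC(=O)N(C)OC | starting material
22 | dilithium dienolate of ethyl 3-oxopentanoate | [Li+].[Li+].CC=C([O-])C=C([O-])OCC | intermediate
23 | ethyl 4-methyl-3,5-dioxoheptanoate | CCC(=O)C(C)C(=O)CC(=O)OCC | intermediate
24 | 6-ethyl-4-hydroxy-5-methyl-2H-pyran-2-one | CCc1oc(=O)cc(O)c1C | intermediate
25 | 3-[(dimethylamino)methyl]-6-ethyl-4-hydroxy-5-methyl-2H-pyran-2-one | CCc1oc(=O)c(CN(C)C)c(O)c1C | intermediate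
26 | 6-ethyl-5-methyl-3-methylidene-2H-pyran-2,4(3H)-dione | CCC1=C(C)C(=O)C(=C)C(=O)O1 | intermediate
27 | 3-{[(2R)-5-acetyl-4,6-dihydroxy-2-(6-methylhepta-1,5-dien-2-yl)-2,3-dihydro-1-benzofuran-7-yl]methyl}-6-ethyl-4-hydroxy-5-methyl-2H-pyran-2-one | C=C(CCC=C(C)C)[C@H]1Cc2c(O)c(C(C)=O)c(O)c(Cc3c(O)c(C)c(CC)oc3=O)c2O1 | target

Total step count: 16. Longest linear sequence: 12 steps (steps 1–4, 6–9, 11–13 and 16).

Steps most likely to fail

1. Step 8 (proposed new method). The very electron-rich benzylic chloride may ionise or alkylate a second molecule before the ring closes, base may be consumed at the acetyl methyl, and facial selectivity in the tethered transition state may be lower than in intermolecular alkylations. The fallback uses known reactions only: it forms C2–C3 by the intermolecular glycolate alkylation and closes the ring at O1–C2 by Mitsunobu inversion. It sets out from 5 and returns to the route at 14.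
 - Phenol 5 is silylated (t-BuMe2SiCl, imidazole, DMF) to 1-{4-[(tert-butyldimethylsilyl)oxy]-3-[(dimethylamino)methyl]-2,6-bis(methoxymethoxy)phenyl}ethanone F1.
 - Ethyl chloroformate converts this into 1-{4-[(tert-butyldimethylsilyl)oxy]-3-(chloromethyl)-2,6-bis(methoxymethoxy)phenyl}ethanone F2.
 - Commercial (R)-4-benzyloxazolidin-2-one is N-acylated (n-BuLi; benzyloxyacetyl chloride) to (4R)-4-benzyl-3-[(benzyloxy)acetyl]-1,3-oxazolidin-2-one F3.
 - The sodium enolate of F3 (NaN(SiMe3)2, THF, −78 °C, Bu4NI) is alkylated by F2, which should give (4R)-3-[(2S)-3-{3-acetyl-6-[(tert-butyldimethylsilyl)oxy]-2,4-bis(methoxymethoxy)phenyl}-2-(benzyloxy)propanoyl]-4-benzyl-1,3-oxazolidin-2-one F4.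
 - Hydrogenolysis (H2, Pd/C) gives (4R)-3-[(2S)-3-{3-acetyl-6-[(tert-butyldimethylsilyl)oxy]-2,4-bis(methoxymethoxy)phenyl}-2-hydroxypropanoyl]-4-benzyl-1,3-oxazolidin-2-one F5.
 - Bu4NF/AcOH frees the phenol to give (4R)-3-{(2S)-3-[3-acetyl-6-hydroxy-2,4-bis(methoxymethoxy)phenyl]-2-hydroxypropanoyl}-4-benzyl-1,3-oxazolidin-2-one F6.
 - Intramolecular Mitsunobu etherification (PPh3, diisopropyl azodicarboxylate, THF) closes O1–C2 with inversion to (4R)-3-{[(2R)-5-acetyl-4,6-bis(methoxymethoxy)-2,3-dihydro-1-benzofuran-2-yl]carbonyl}-4-benzyl-1,3-oxazolidin-2-one F7, which differs from 13 only in the auxiliary configuration.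
 - LiSEt in THF at 0 °C then gives thioester 14.

2. Step 12. The titanium reagent may also methylenate the C5 acetyl group, strip an acetal ether by Lewis acidity, or epimerise C2 through enolisation of the alpha-aryloxy ketone. The fallback changes the order of events and sets out from 17. The methoxymethyl ethers are removed first (HCl, aqueous MeOH, rt), before any acid-sensitive 1,1-disubstituted alkene is present, to give 1-[(2R)-5-acetyl-4,6-dihydroxy-2,3-dihydro-1-benzofuran-2-yl]-5-methylhex-4-en-1-one F8. Excess Zn/CH2Br2/TiCl4 reagent, which tolerates free hydroxyl groups, should then methylenate only the side-chain ketone, because the C5 acetyl group is locked as a chelated vinylogous acid. This returns to the route at 19 and also takes the acid step away from the diene.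

3. Step 6. The benzylic dimethylamino group may be quaternised by the alpha-bromo imide in competition with O-alkylation, and the phenoxide may attack the imide carbonyl. The fallback avoids any alkyl halide and sets out from 5 and 6. Oxazolidinone 6 is N-acylated (n-BuLi, THF, −78 °C; benzyloxyacetyl chloride) to (4S)-4-benzyl-3-[(benzyloxy)acetyl]-1,3-oxazolidin-2-one F9. Hydrogenolysis (H2, Pd/C, EtOAc) gives (4S)-4-benzyl-3-(hydroxyacetyl)-1,3-oxazolidin-2-one F10. Mitsunobu etherification of phenol 5 with F10 (PPh3, diisopropyl azodicarboxylate, THF, 0 °C) forms the aryl ether and returns to the route at 10.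

Further compounds
F1 | step 8 | 1-{4-[(tert-butyldimethylsilyl)oxy]-3-[(dimethylamino)methyl]-2,6-bis(methoxymethoxy)phenyl}ethanone | CC(=O)c1c(OCOC)cc(O[Si](C)(C)C(C)(C)C)c(CN(C)C)c1OCOC
F2 | step 8 | 1-{4-[(tert-butyldimethylsilyl)oxy]-3-(chloromethyl)-2,6-bis(methoxymethoxy)phenyl}ethanone | CC(=O)c1c(OCOC)cc(O[Si](C)(C)C(C)(C)C)c(CCl)c1OCOC
F3 | step 8 | (4R)-4-benzyl-3-[(benzyloxy)acetyl]-1,3-oxazolidin-2-one | O=C(COCc1ccccc1)N1[C@H](Cc2ccccc2)COC1=O
F4 | step 8 | (4R)-3-[(2S)-3-{3-acetyl-6-[(tert-butyldimethylsilyl)oxy]-2,4-bis(methoxymethoxy)phenyl}-2-(benzyloxy)propanoyl]-4-benzyl-1,3-oxazolidin-2-one | O=C([C@H](Cc1c(O[Si](C)(C)C(C)(C)C)cc(OCOC)c(C(C)=O)c1OCOC)OCc1ccccc1)N1[C@H](Cc2ccccc2)COC1=O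
F5 | step 8 | (4R)-3-[(2S)-3-{3-acetyl-6-[(tert-butyldimethylsilyl)oxy]-2,4-bis(methoxymethoxy)phenyl}-2-hydroxypropanoyl]-4-benzyl-1,3-oxazolidin-2-one | O=C([C@H](Cc1c(O[Si](C)(C)C(C)(C)C)cc(OCOC)c(C(C)=O)c1OCOC)O)N1[C@H](Cc2ccccc2)COC1=O
F6 | step 8 | (4R)-3-{(2S)-3-[3-acetyl-6-hydroxy-2,4-bis(methoxymethoxy)phenyl]-2-hydroxypropanoyl}-4-benzyl-1,3-oxazolidin-2-one | O=C([C@H](Cc1c(O)cc(OCOC)c(C(C)=O)c1OCOC)O)N1[C@H](Cc2ccccc2)COC1=O
F7 | step 8 | (4R)-3-{[(2R)-5-acetyl-4,6-bis(methoxymethoxy)-2,3-dihydro-1-benzofuran-2-yl]carbonyl}-4-benzyl-1,3-oxazolidin-2-one | O=C([C@H]1Cc2c(OCOC)c(C(C)=O)c(OCOC)cc2O1)N1[C@H](Cc2ccccc2)COC1=O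
F8 | step 12 | 1-[(2R)-5-acetyl-4,6-dihydroxy-2,3-dihydro-1-benzofuran-2-yl]-5-methylhex-4-en-1-one | CC(C)=CCCC(=O)[C@H]1Cc2c(O)c(C(C)=O)c(O)cc2O1
F9 | step 6 | (4S)-4-benzyl-3-[(benzyloxy)acetyl]-1,3-oxazolidin-2-one | O=C(COCc1ccccc1)N1[C@@H](Cc2ccccc2)COC1=O
F10 | step 6 | (4S)-4-benzyl-3-(hydroxyacetyl)-1,3-oxazolidin-2-one | O=C(CO)N1[C@@H](Cc2ccccc2)COC1=O
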